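## Retrosynthetic overview

- The target is (2R,3S,4R)-configured, with all three ring C substituents equatorial, and is reached by global debenzylation of its tetra-O-benzyl ether.
- Ring C is the only ring made. It is cut at O1–C2 (6-endo opening of a trans-epoxide by a ring A phenoxide, the ring-closing bond) and at C4–C4a (ortho-hydroxyalkylation); both bonds are made in one flask from a ring A resorcinol and a ring B (2R,3S)-epoxy aldehyde.
- Enabling feature: ring A is symmetric about the C4a···C7 axis (oxygens at C5 and C8a, methoxyls at C6 and C8). The single C–H of the resorcinol therefore becomes C4a and either neighbouring oxygen can become O1. C2 is benzylic to ring B and para to its C4′ oxygen, which steers the phenoxide to C2.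
- The epoxy aldehyde comes from 3,4,5-tris(benzyloxy)benzaldehyde (olefination, reduction, Sharpless epoxidation as the only absolute stereo-defining event, oxidation). The resorcinol comes from 2,6-dimethoxyphenol (benzylation, double bromination, borylation, oxidation).
- Order of ring formation: rings A and B are bought as arenes and ring C is closed last. C3 is set by catalysis, C2 by inversion of the epoxide carbon, and C4 by chelation relay from C3.

Key step: step 9

Remark: the SMILES is read as the 2,3-trans-3,4-trans isomer (2R,3S,4R), and both starting arenes are taken as commercial materials.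

## Route

Step 1
Reactants: 1 2,6-dimethoxyphenol
Product: 2 2-(benzyloxy)-1,3-dimethoxybenzene
Conditions: BnBr, K2CO3, DMF, 60 °C
Reagents that add atoms: benzyl bromide, BrCc1ccccc1
Why: Williamson etherification of the acidic phenol installs the single protecting group of ring A (the future 7-OH) as a benzyl ether that is removed at the end together with those of ring B.

Step 2
Reactants: 2 2-(benzyloxy)-1,3-dimethoxybenzene
Product: 3 3-(benzyloxy)-1,5-dibromo-2,4-dimethoxybenzene
Conditions: NBS (2.1 equiv), MeCN, 0 °C → rt, dark
Reagents that add atoms: N-bromosuccinimide, O=C1CCC(=O)N1Br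
Why: Electrophilic aromatic bromination of the 1,2,3-trioxygenated ring should go twice to the positions ortho to one methoxyl and para to the other, because the central benzyloxy group is twisted out of conjugation and its para position is the least activated site.

Step 3
Reactants: 3 3-(benzyloxy)-1,5-dibromo-2,4-dimethoxybenzene
Product: 4 2,2'-[5-(benzyloxy)-4,6-dimethoxy-1,3-phenylene]bis(4,4,5,5-tetramethyl-1,3,2-dioxaborolane)
Conditions: B2pin2 (2.5 equiv), Pd(dppf)Cl2 (5 mol%), KOAc, 1,4-dioxane, 90 °C
Reagents that add atoms: bis(pinacolato)diboron, CC1(C)OB(OC1(C)C)B1OC(C)(C)C(C)(C)O1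
Why: Miyaura borylation should exchange both aryl bromides, each with only one ortho substituent, for boronic esters under conditions that leave the benzyl ether untouched.

Step 4
Reactants: 4 2,2'-[5-(benzyloxy)-4,6-dimethoxy-1,3-phenylene]bis(4,4,5,5-tetramethyl-1,3,2-dioxaborolane)
Product: 5 5-(benzyloxy)-4,6-dimethoxybenzene-1,3-diol
Conditions: 30% H2O2, aq NaOH, THF, 0 °C, argon; then aq HCl to pH 5
Reagents that add atoms: hydrogen peroxide, OO
Why: Oxidation of arylboronic esters with basic hydrogen peroxide (1,2-aryl shift from boron to oxygen) should turn both C–B bonds into phenols and so complete the symmetric ring A, whose only C–H now lies between two equivalent hydroxyl groups.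

Step 5
Reactants: 6 3,4,5-tris(benzyloxy)benzaldehyde
Product: 7 ethyl (E)-3-[3,4,5-tris(benzyloxy)phenyl]prop-2-enoate
Conditions: (EtO)2P(O)CH2CO2Et, LiCl, DBU, MeCN, rt
Reagents that add atoms: triethyl phosphonoacetate, CCOC(=O)CP(=O)(OCC)OCC
Why: Horner–Wadsworth–Emmons olefination with a stabilized phosphonate should give the (E)-cinnamate that is needed for a trans-epoxide.

Step 6
Reactants: 7 ethyl (E)-3-[3,4,5-tris(benzyloxy)phenyl]prop-2-enoate
Product: 8 (E)-3-[3,4,5-tris(benzyloxy)phenyl]prop-2-en-1-ol
Conditions: i-Bu2AlH (2.5 equiv), CH2Cl2, −78 °C; aq potassium sodium tartrate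
Reagents that add atoms: none
Why: 1,2-Reduction of the conjugated ester with i-Bu2AlH should give the allylic alcohol without touching the alkene or the benzyl ethers.

Step 7
Reactants: 8 (E)-3-[3,4,5-tris(benzyloxy)phenyl]prop-2-en-1-ol
Product: 9 [(2S,3S)-3-[3,4,5-tris(benzyloxy)phenyl]oxiran-2-yl]methanol
Conditions: Ti(OiPr)4 (10 mol%), L-(+)-diisopropyl tartrate (12 mol%), t-BuOOH (2 equiv, isooctane), 4 Å MS, CH2Cl2, −25 °C
Reagents that add atoms: tert-butyl hydroperoxide, CC(C)(C)OO
Why: Sharpless asymmetric epoxidation of the (E)-allylic alcohol with the L-(+)-tartrate ligand should deliver oxygen to the face that gives the (2S,3S)-epoxy alcohol, and this one catalytic event fixes the absolute configuration of the whole target (C3 directly, C2 after inversion).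

Step 8
Reactants: 9 [(2S,3S)-3-[3,4,5-tris(benzyloxy)phenyl]oxiran-2-yl]methanol
Product: 10 (2R,3S)-3-[3,4,5-tris(benzyloxy)phenyl]oxirane-2-carbaldehyde
Conditions: Dess–Martin periodinane, pyridine, CH2Cl2, 0 °C → rt; used at once
Reagents that add atoms: none
Why: Buffered Dess–Martin oxidation should take the primary alcohol to the aldehyde under non-acidic conditions that spare the acid-labile aryl epoxide and the α-stereocenter (the descriptor at C2 changes only through the priority rules).

Step 9
Reactants: 5 5-(benzyloxy)-4,6-dimethoxybenzene-1,3-diol; 10 (2R,3S)-3-[3,4,5-tris(benzyloxy)phenyl]oxirane-2-carbaldehyde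
Product: 13 (2R,3S,4R)-7-(benzyloxy)-6,8-dimethoxy-2-[3,4,5-tris(benzyloxy)phenyl]chromane-3,4,5-triol, via magnesium resorcinolate 11 (not isolated), via magnesium-bound threo epoxy alcohol 12 (not isolated)
Conditions: 5, n-Bu2Mg (1.0 equiv), toluene, 0 °C → rt; then 10 (1.05 equiv) in CH2Cl2, −30 °C → rt; aq NH4Cl
Reagents that add atoms: none
Why: Proposed new method: a one-flask ortho-hydroxyalkylation/epoxide-opening annulation in which the magnesium resorcinolate 11 binds aldehyde 10 through its carbonyl and epoxide oxygens and attacks the carbonyl with its only free ring carbon through a six-membered, metal-templated transition state, after which one of the two equivalent ortho aryloxides of 12 opens the magnesium-activated epoxide at the benzylic carbon C2. The closest known reaction types are the ortho-selective hydroxyalkylation of magnesium phenoxides with aldehydes (chelating α-oxygenated aldehydes included) and the 6-endo cyclization of 2-hydroxyaryl epoxides to trans-flavan-3-ols and trans-dihydroflavonols; what is new is their combination with an α,β-epoxy aldehyde as the three-carbon partner. Ring C closes by a 6-endo-tet epoxide opening that forms the O1–C2 bond. C4 is set by chelation control (attack on the carbonyl face anti to the epoxide carbon C2 of the five-membered chelate of divalent magnesium gives the threo epoxy alcohol, hence 3,4-trans), C2 by stereospecific inversion of the epoxide carbon (hence 2,3-trans), and C3 is carried over unchanged from the asymmetric epoxidation. The step needs C- over O-attack on the aldehyde, threo over erythro addition and 6-endo over 5-exo opening; the first should be secured by the magnesium phenoxide in a non-coordinating, halide-free medium, the second by the chelate, and the third by the para-oxygenated ring B, which makes C2 the electrophilic epoxide carbon while C3 is deactivated by its two flanking C–O bonds. Because ring A has no other C–H and its two ortho oxygens are equivalent, neither regioisomers nor a second hydroxyalkylation can arise.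

Step 10
Reactants: 13 (2R,3S,4R)-7-(benzyloxy)-6,8-dimethoxy-2-[3,4,5-tris(benzyloxy)phenyl]chromane-3,4,5-triol
Product: 14 (2R,3S,4R)-6,8-dimethoxy-2-(3,4,5-trihydroxyphenyl)chromane-3,4,5,7-tetrol
Conditions: H2 (1 atm), Pd(OH)2/C, THF/EtOAc, rt, neutral; filter under argon
Reagents that add atoms: none
Why: Catalytic hydrogenolysis of the four aryl benzyl ethers, the usual last step for benzylated flavan-3-ols, should be much faster under neutral conditions than cleavage of the C4–OH or C2–O1 benzylic bonds and touches no stereocenter.

## Compound list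

1 | 2,6-dimethoxyphenol | COc1cccc(OC)c1O | starting material
2 | 2-(benzyloxy)-1,3-dimethoxybenzene | COc1cccc(OC)c1OCc1ccccc1 | intermediate
3 | 3-(benzyloxy)-1,5-dibromo-2,4-dimethoxybenzene | COc1c(Br)cc(Br)c(OC)c1OCc1ccccc1 | intermediate
4 | 2,2'-[5-(benzyloxy)-4,6-dimethoxy-1,3-phenylene]bis(4,4,5,5-tetramethyl-1,3,2-dioxaborolane) | COc1c(B2OC(C)(C)C(C)(C)O2)cc(B2OC(C)(C)C(C)(C)O2)c(OC)c1OCc1ccccc1 | intermediate
5 | 5-(benzyloxy)-4,6-dimethoxybenzene-1,3-diol | COc1c(O)cc(O)c(OC)c1OCc1ccccc1 | intermediate
6 | 3,4,5-tris(benzyloxy)benzaldehyde | O=Cc1cc(OCc2ccccc2)c(OCc2ccccc2)c(OCc2ccccc2)c1 | starting material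
7 | ethyl (E)-3-[3,4,5-tris(benzyloxy)phenyl]prop-2-enoate | CCOC(=O)/C=C/c1cc(OCc2ccccc2)c(OCc2ccccc2)c(OCc2ccccc2)c1 | intermediate
8 | (E)-3-[3,4,5-tris(benzyloxy)phenyl]prop-2-en-1-ol | OC/C=C/c1cc(OCc2ccccc2)c(OCc2ccccc2)c(OCc2ccccc2)c1 | intermediate
9 | [(2S,3S)-3-[3,4,5-tris(benzyloxy)phenyl]oxiran-2-yl]methanol | OC[C@@H]1O[C@H]1c1cc(OCc2ccccc2)c(OCc2ccccc2)c(OCc2ccccc2)c1 | intermediate
10 | (2R,3S)-3-[3,4,5-tris(benzyloxy)phenyl]oxirane-2-carbaldehyde | O=C[C@@H]1O[C@H]1c1cc(OCc2ccccc2)c(OCc2ccccc2)c(OCc2ccccc2)c1 | intermediate
11 | magnesium 5-(benzyloxy)-4,6-dimethoxybenzene-1,3-diolate (formed in the flask, not isolated) | [Mg+2].COc1c([O-])cc([O-])c(OC)c1OCc1ccccc1 | intermediate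
12 | magnesium bis(phenoxide) of (R)-[4-(benzyloxy)-2,6-dihydroxy-3,5-dimethoxyphenyl]{(2S,3S)-3-[3,4,5-tris(benzyloxy)phenyl]oxiran-2-yl}methanol (formed in the flask, not isolated) | [Mg+2].COc1c([O-])c([C@@H](O)[C@@H]2O[C@H]2c2cc(OCc3ccccc3)c(OCc3ccccc3)c(OCc3ccccc3)c2)c([O-])c(OC)c1OCc1ccccc1 | intermediate
13 | (2R,3S,4R)-7-(benzyloxy)-6,8-dimethoxy-2-[3,4,5-tris(benzyloxy)phenyl]chromane-3,4,5-triol | COc1c(OCc2ccccc2)c(OC)c3c(c1O)[C@@H](O)[C@H](O)[C@@H](c4cc(OCc5ccccc5)c(OCc5ccccc5)c(OCc5ccccc5)c4)O3 | intermediate
14 | (2R,3S,4R)-6,8-dimethoxy-2-(3,4,5-trihydroxyphenyl)chromane-3,4,5,7-tetrol | COc1c(O)c(OC)c2c(c1O)[C@@H](O)[C@H](O)[C@@H](c1cc(O)c(O)c(O)c1)O2 | target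

## Step count and risks

Total step count: 10 (steps 1–4 build the ring A fragment, steps 5–8 the ring B fragment, steps 9–10 join and finish).
Longest linear sequence: 6 steps (steps 5, 6, 7, 8, 9, 10; the branch through steps 1–4 is equally long).

Three steps most likely to fail:

1. Step 9 (bears the label). What may go wrong:
   - erosion of facial selectivity in the carbonyl addition, giving erythro instead of threo and hence 3,4-cis;
   - Lewis-acid-induced rearrangement or premature opening of the epoxy aldehyde before C–C bond formation;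
   - competing 5-exo opening;
   - ionization of the C4–O bond of the product.

   Fallback in known chemistry, setting out from 5 and 10 and coming back to the route at 13. Compound 5 would be converted with chloromethyl methyl ether and i-Pr2NEt (CH2Cl2) into bis(methoxymethyl) ether F1. Directed ortho-lithiation of the bis(methoxymethyl) ether F1 at the carbon between the two acetal oxygens (n-BuLi, THF, 0 °C) and addition of the aryllithium to 10 at −78 °C should give epoxy alcohol F2 as a mixture of carbinol epimers. Dess–Martin oxidation would converge this mixture to the single epoxy ketone F3, a doubly protected chalcone epoxide. HCl in MeOH/THF should remove both acetals and close ring C by the same O1–C2 bond (6-endo opening at C2) to give trans-dihydroflavonol F4. Reduction with NaBH4 (EtOH/THF, 0 °C), which for 2,3-trans-dihydroflavonols should deliver hydride so as to give mainly the 3,4-trans diol, leads back to 13.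

2. Step 10. What may go wrong: over-reduction by hydrogenolysis of the C4–O bond, which is benzylic to the electron-rich ring A, or acid-trace ionization at C4 during debenzylation, followed by air oxidation of the free pyrogallol. Fallback setting out from 13 and coming back at 14: the route is reordered so that the debenzylation is run at the ketone level. Selective oxidation of the benzylic C4 carbinol of 13 with MnO2 (CH2Cl2, rt) should give dihydroflavonol F4, the compound already met in the fallback to step 9. Its C4 carbonyl is hydrogen-bonded to 5-OH and inert to hydrogenolysis, so H2 with Pd/C (EtOAc/MeOH) should give free dihydroflavonol F5. NaBH4 in EtOH at 0 °C, the common way from 2,3-trans-dihydroflavonols to 2,3-trans-3,4-trans flavan-3,4-diols, should then give 14.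

3. Step 7. What may go wrong: opening of the electron-rich benzylic epoxide by alkoxide or tartrate under the titanium Lewis acid, or incomplete enantioselection. Fallback setting out from 8 and coming back at 10, which also bypasses step 8: oxidation of 8 with MnO2 (CH2Cl2, rt) should give enal F6. Iminium-catalysed nucleophilic epoxidation of enal F6 with aqueous H2O2 and (R)-2-{bis[3,5-bis(trifluoromethyl)phenyl][(trimethylsilyl)oxy]methyl}pyrrolidine (10 mol%) in CH2Cl2 at rt should give the trans-(2R,3S)-epoxy aldehyde 10 directly, with no titanium Lewis acid and no separate oxidation of an epoxy alcohol.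

Further compounds
F1 | step 9 | 3-(benzyloxy)-2,4-dimethoxy-1,5-bis(methoxymethoxy)benzene | COCOc1cc(OCOC)c(OC)c(OCc2ccccc2)c1OC
F2 | step 9 | [4-(benzyloxy)-3,5-dimethoxy-2,6-bis(methoxymethoxy)phenyl]{(2S,3S)-3-[3,4,5-tris(benzyloxy)phenyl]oxiran-2-yl}methanol, both carbinol epimers | OC(c1c(OCOC)c(OC)c(OCc2ccccc2)c(OC)c1OCOC)[C@@H]3O[C@H]3c4cc(OCc5ccccc5)c(OCc5ccccc5)c(OCc5ccccc5)c4
F3 | step 9 | [4-(benzyloxy)-3,5-dimethoxy-2,6-bis(methoxymethoxy)phenyl]{(2R,3S)-3-[3,4,5-tris(benzyloxy)phenyl]oxiran-2-yl}methanone | O=C(c1c(OCOC)c(OC)c(OCc2ccccc2)c(OC)c1OCOC)[C@@H]3O[C@H]3c4cc(OCc5ccccc5)c(OCc5ccccc5)c(OCc5ccccc5)c4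
F4 | step 9 | (2R,3R)-7-(benzyloxy)-3,5-dihydroxy-6,8-dimethoxy-2-[3,4,5-tris(benzyloxy)phenyl]chroman-4-one | COc1c(OCc2ccccc2)c(OC)c3c(c1O)C(=O)[C@H](O)[C@@H](c4cc(OCc5ccccc5)c(OCc5ccccc5)c(OCc5ccccc5)c4)O3
F5 | step 10 | (2R,3R)-3,5,7-trihydroxy-6,8-dimethoxy-2-(3,4,5-trihydroxyphenyl)chroman-4-one | COc1c(O)c(OC)c2c(c1O)C(=O)[C@H](O)[C@@H](c1cc(O)c(O)c(O)c1)O2
F6 | step 7 | (E)-3-[3,4,5-tris(benzyloxy)phenyl]prop-2-enal | O=C/C=C/c1cc(OCc2ccccc2)c(OCc2ccccc2)c(OCc2ccccc2)c1
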